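## Retrosynthetic overview
1. The oxepane is closed last. The C3 tertiary alcohol displaces a C16 primary triflate, and C16–OH and C15 come from hydroboration of a C14 isopropenyl group.
2. The C11 acetate and C12 methyl come from a C11 ketone by α-methylenation. Hydride, proton and hydride are then all delivered to the open α face.
3. The oxonene is closed by ring-closing metathesis at C6=C7 (Z).
4. Ring A and the oxolane form together. Iodonium-triggered etherification of a 1-alkenylcyclopentane 1,3-diol is followed by a 1,2-shift of C1 from C11 to C10 (cyclopentanol → cyclohexanone, oxane → oxolane).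
5. The cyclopentanol comes from cyclopentenone, isopropenyl Grignard and a C2–C6 aldehyde (conjugate addition/aldol), then a C7–C10 alkenylcerium. Ring order: cyclopentane → (oxane) → ring A + oxolane → oxonene → oxepane.

Assumption: locants C1–C20 follow the usual asbestinin numbering. C1/C10 are the ring fusion, C2 and C9 the oxolane carbons, C3 the tertiary ether carbon, C11 the acetoxy carbon, C12 the methyl-bearing carbon, and C14–C15–C16 the side arm. The β face of ring A is the one that carries C2 and C9.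

## Route

Step 1
Reactants: 1 (R)-2-methylglycidol; 2 allylmagnesium bromide
Product: 3 (2S)-2-methylhex-5-ene-1,2-diol
Conditions: 2 (2.5 equiv), CuI (10 mol %), THF, −30 to 0 °C; then H2O
Reagents that add atoms: none
Why: Copper-catalysed SN2 opening of the 2,2-disubstituted epoxide at its CH2 terminus leaves the bought C3 stereocentre untouched, and the Payne shift of the alkoxide is degenerate and does not racemise it.

Step 2
Reactants: 3 (2S)-2-methylhex-5-ene-1,2-diol
Product: 4 (2S)-2-methyl-1,2-bis(triethylsilyloxy)hex-5-ene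
Conditions: Et3SiOTf (2.3 equiv), 2,6-lutidine (3 equiv), CH2Cl2, −78 to 0 °C
Reagents that add atoms: triethylsilyl triflate, CC[Si](CC)(CC)OS(=O)(=O)C(F)(F)F
Why: Silyl triflate silylation covers the hindered tertiary alcohol as well as the primary one, and triethylsilyl is slow to migrate between vicinal oxygens at low temperature.

Step 3
Reactants: 4 (2S)-2-methyl-1,2-bis(triethylsilyloxy)hex-5-ene
Product: 5 (2S)-2-methyl-2-(triethylsilyloxy)hex-5-enal
Conditions: (COCl)2, DMSO, CH2Cl2, −78 to −40 °C; Et3N, −78 to 23 °C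
Reagents that add atoms: none
Why: Under Swern oxidation conditions only the unhindered primary triethylsilyl ether is cleaved and oxidised, and the product has no α hydrogen so C3 cannot epimerise.

Step 4
Reactants: 6 cyclopent-2-en-1-one; 7 isopropenylmagnesium bromide; 5 (2S)-2-methyl-2-(triethylsilyloxy)hex-5-enal
Product: 9 (2R,3R)-2-[(1S,2S)-1-hydroxy-2-methyl-2-(triethylsilyloxy)hex-5-en-1-yl]-3-(prop-1-en-2-yl)cyclopentan-1-one, via magnesium enolate 8 (not isolated)
Conditions: CuBr·SMe2 (5 mol %), Josiphos-type ferrocenyl diphosphine (6 mol %, the antipode giving the 3R adduct), 7 (1.1 equiv), t-BuOMe, −75 °C; then 5 (0.9 equiv), −75 °C; then H2O; chromatography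
Reagents that add atoms: none
Why: Copper-catalysed asymmetric conjugate addition sets C14, the aldehyde adds trans to the new isopropenyl group (C1), the Zimmerman–Traxler chair of the E-configured cyclic enolate gives the anti aldol (C2), and the minor enantiomeric enolate is purged as a separable diastereomer because 5 is enantiopure.

Step 5
Reactants: 10 3-chloro-2-methylprop-1-ene; 11 ethynylmagnesium bromide
Product: 12 2-methylpent-1-en-4-yne
Conditions: CuCl (5 mol %), THF, 0 to 40 °C
Reagents that add atoms: none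
Why: Copper-catalysed allylic substitution of an alkynyl Grignard reagent is the standard entry to skipped 1,4-enynes.

Step 6
Reactants: 12 2-methylpent-1-en-4-yne
Product: 14 (1E)-1-iodo-4-methylpenta-1,4-diene, via alkenylzirconocene chloride 13 (not isolated)
Conditions: Cp2Zr(H)Cl (1.1 equiv), CH2Cl2, 23 °C; I2 (1.05 equiv), 0 °C
Reagents that add atoms: iodine, II
Why: Hydrozirconation is syn, terminal-selective and much faster on the alkyne than on the 1,1-disubstituted alkene, and iodinolysis with retention gives the pure E iodide.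

Step 7
Reactants: 14 (1E)-1-iodo-4-methylpenta-1,4-diene; 9 the aldol of step 4
Product: 17 (1S,2R,3R)-2-[(1S,2S)-1-hydroxy-2-methyl-2-(triethylsilyloxy)hex-5-en-1-yl]-1-[(1E)-4-methylpenta-1,4-dien-1-yl]-3-(prop-1-en-2-yl)cyclopentan-1-ol, via alkenyllithium 15 (not isolated), via alkenylcerium dichloride 16 (not isolated)
Conditions: 14 (2.6 equiv), t-BuLi (5.2 equiv), Et2O, −78 °C; CeCl3 (2.7 equiv), THF, −78 °C; then 9, −78 °C; then H2O
Reagents that add atoms: none
Why: The weakly basic organocerium reagent adds 1,2 to the β-hydroxy ketone without retro-aldol and attacks C11 anti to the bulky C1 side chain, so the C11 hydroxyl ends cis and the alkenyl group trans to that chain.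

Step 8
Reactants: 17 the alkenylcyclopentane diol of step 7
Product: 20 (1S,3S,3aR,7R,7aS)-1-[(2S)-2-hydroxyhex-5-en-2-yl]-3-(2-methylprop-2-en-1-yl)-7-(prop-1-en-2-yl)hexahydro-2-benzofuran-4(1H)-one, via iodo-oxane 18 (not isolated), via silyl ether ketone 19 (not isolated)
Conditions: N-iodosuccinimide (1.1 equiv), 4 Å MS, CH2Cl2, −40 °C; AgOTf (1.2 equiv), 2,6-di-tert-butylpyridine (1.5 equiv), −40 to 0 °C; filter; HF·pyridine, THF, 0 to 23 °C
Reagents that add atoms: none
Why: Proposed new method: iodonium activation of the C9=C10 alkene lets the C2 hydroxyl close only the 6-endo oxane (the 5-exo mode would need a trans-fused bicyclo[3.3.0] ring); anti addition to the E alkene puts iodine equatorial in an all-equatorial chair and so antiperiplanar to the C11–C1 bond; silver-assisted loss of iodide then drives a stereospecific semipinacol 1,2-shift of C1 from C11 to C10 (retention at C1, inversion at C10) that expands cyclopentanol to cyclohexanone, contracts oxane to oxolane and sets C9 and C10; the closest known reaction types are the halonium-induced semipinacol rearrangement of allylic alcohols, the silver-promoted halohydrin ring expansion and the Prins–pinacol ring-enlarging tetrahydrofuran annulation.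

Step 9
Reactants: 20 the bicyclic keto alcohol of step 8
Product: 21 (6Z)-oxonene keto alcohol (C11 ketone; C3 tertiary alcohol; C14 isopropenyl; 1S,2S,3S,9S,10R,14R)
Conditions: second-generation Grubbs catalyst (H2IMes)(PCy3)Cl2Ru=CHPh (10 mol %), CH2Cl2 (1 mM), 40 °C
Reagents that add atoms: none
Why: Ring-closing metathesis joins the two side chains held cis on the convex oxolane face, the nine-membered ring allows only the Z alkene, and the α-branched isopropenyl group is too hindered to compete.

Step 10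
Reactants: 21 (6Z)-oxonene keto alcohol; 22 N,N-dimethylmethyleneiminium iodide (Eschenmoser salt)
Product: 25 12-methylene oxonene keto alcohol (C11 ketone conjugated to C12=C20H2; 1S,2S,3S,9S,10R,14R;6Z), via Mannich base 23 (not isolated), via methiodide 24 (not isolated)
Conditions: LDA (2.2 equiv), THF, −78 °C; 22 (1.5 equiv), −78 to 23 °C; H2O; MeI, CH2Cl2, 23 °C; DBU, 23 °C
Reagents that add atoms: none
Why: Kinetic deprotonation takes the C12 methylene and not the hindered C10 methine, and the Mannich reaction, quaternisation and Hofmann-type elimination install C20 as an exocyclic methylene.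

Step 11
Reactants: 25 12-methylene oxonene keto alcohol
Product: 27 (11R,12R)-diol (C11 β-OH; C12 β-CH3; C3 tertiary OH; 1S,2S,3S,9S,10S,11R,12R,14R;6Z), via methyl ketone 26 (not isolated)
Conditions: LiBH(s-Bu)3 (1.2 equiv), THF, −78 °C; MeOH, −78 °C; NaBH4, −78 to −20 °C
Reagents that add atoms: none
Why: Conjugate hydride reduction gives the C11–C12 enolate, kinetic protonation from the α face (the β face is blocked by the axial C10–C9 bond) places the methyl β, and immediate axial α-face hydride attack on the ketone gives the equatorial β alcohol before C12 can epimerise.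

Step 12
Reactants: 27 (11R,12R)-diol; 28 acetic anhydride
Product: 29 11-acetate (C3 tertiary OH free; C14 isopropenyl; 1S,2S,3S,9S,10R,11R,12R,14R;6Z)
Conditions: 28 (3 equiv), pyridine, DMAP (10 mol %), CH2Cl2, 23 °C
Reagents that add atoms: none
Why: DMAP-catalysed acylation esterifies the secondary C11 alcohol, while the hindered tertiary C3 alcohol does not react under these conditions.

Step 13
Reactants: 29 11-acetate
Product: 31 (15R)-16-hydroxy 11-acetate (C16 primary OH; C3 tertiary OH; 1S,2S,3S,9S,10R,11R,12R,14S,15R;6Z), via trialkylborane 30 (not isolated)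
Conditions: 9-BBN (3 equiv), THF, 0 to 23 °C; NaBO3·4H2O, THF–H2O, 23 °C
Reagents that add atoms: sodium perborate, [Na+].[Na+].O[B-]1(O)OO[B-](O)(O)OO1
Why: Anti-Markovnikov hydroboration with 9-BBN selects the 1,1-disubstituted over the trisubstituted alkene, and in the A(1,3)-minimised rotamer (H14 eclipsing C=CH2) the borane approaches from the C13 side, away from C1 and C2, which gives 15R; the mild perborate oxidation spares the acetate.

Step 14
Reactants: 31 (15R)-16-hydroxy 11-acetate
Product: 33 11-acetoxy-4-deoxyasbestinin D (CNP0177382.3), via primary triflate 32 (not isolated)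
Conditions: Tf2O (1.2 equiv), 2,6-lutidine (4 equiv), CH2Cl2, −78 to 23 °C
Reagents that add atoms: none
Why: Only the primary alcohol is triflated, and the nearby C3 tertiary alcohol displaces it in an intramolecular Williamson-type SN2 reaction at CH2, which closes the trans-fused oxepane without touching a stereocentre.

## Compound list
1 | (R)-2-methylglycidol, (2R)-(2-methyloxiran-2-yl)methanol | OC[C@@]1(C)OC1 | starting material
2 | allylmagnesium bromide | C=CC[Mg]Br | starting material
3 | (2S)-2-methylhex-5-ene-1,2-diol | OC[C@@](C)(O)CCC=C | intermediate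
4 | (2S)-2-methyl-1,2-bis(triethylsilyloxy)hex-5-ene | CC[Si](CC)(CC)OC[C@@](C)(O[Si](CC)(CC)CC)CCC=C | intermediate
5 | (2S)-2-methyl-2-(triethylsilyloxy)hex-5-enal | O=C[C@@](C)(O[Si](CC)(CC)CC)CCC=C | intermediate
6 | cyclopent-2-en-1-one | O=C1C=CCC1 | starting material
7 | isopropenylmagnesium bromide | CC(=C)[Mg]Br | starting material
8 | bromomagnesium (3R)-3-(prop-1-en-2-yl)cyclopent-1-en-1-olate | Br[Mg]OC1=C[C@H](C(C)=C)CC1 | intermediate
9 | (2R,3R)-2-[(1S,2S)-1-hydroxy-2-methyl-2-(triethylsilyloxy)hex-5-en-1-yl]-3-(prop-1-en-2-yl)cyclopentan-1-one | O=C1CC[C@@H](C(C)=C)[C@@H]1[C@H](O)[C@@](C)(O[Si](CC)(CC)CC)CCC=C | intermediate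
10 | 3-chloro-2-methylprop-1-ene | CC(=C)CCl | starting material
11 | ethynylmagnesium bromide | C#C[Mg]Br | starting material
12 | 2-methylpent-1-en-4-yne | CC(=C)CC#C | intermediate
13 | chlorobis(cyclopentadienyl)[(1E)-4-methylpenta-1,4-dien-1-yl]zirconium | CC(=C)C/C=C/[Zr](Cl)(C1C=CC=C1)C1C=CC=C1 | intermediate
14 | (1E)-1-iodo-4-methylpenta-1,4-diene | CC(=C)C/C=C/I | intermediate
15 | (1E)-4-methylpenta-1,4-dien-1-yllithium | CC(=C)C/C=C/[Li] | intermediate
16 | dichloro[(1E)-4-methylpenta-1,4-dien-1-yl]cerium | CC(=C)C/C=C/[Ce](Cl)Cl | intermediate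
17 | (1S,2R,3R)-2-[(1S,2S)-1-hydroxy-2-methyl-2-(triethylsilyloxy)hex-5-en-1-yl]-1-[(1E)-4-methylpenta-1,4-dien-1-yl]-3-(prop-1-en-2-yl)cyclopentan-1-ol | O[C@]1(/C=C/CC(C)=C)CC[C@@H](C(C)=C)[C@@H]1[C@H](O)[C@@](C)(O[Si](CC)(CC)CC)CCC=C | intermediate
18 | (1S,3S,4S,4aR,7R,7aR)-4-iodo-3-(2-methylprop-2-en-1-yl)-7-(prop-1-en-2-yl)-1-[(2S)-2-(triethylsilyloxy)hex-5-en-2-yl]hexahydrocyclopenta[c]pyran-4a(1H)-ol | O[C@]12CC[C@@H](C(C)=C)[C@@H]1[C@@H]([C@@](C)(O[Si](CC)(CC)CC)CCC=C)O[C@@H](CC(C)=C)[C@@H]2I | intermediate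
19 | (1S,3S,3aR,7R,7aS)-3-(2-methylprop-2-en-1-yl)-7-(prop-1-en-2-yl)-1-[(2S)-2-(triethylsilyloxy)hex-5-en-2-yl]hexahydro-2-benzofuran-4(1H)-one | O=C1[C@@H]2[C@H]([C@@H](CC1)C(C)=C)[C@H](O[C@H]2CC(C)=C)[C@@](C)(O[Si](CC)(CC)CC)CCC=C | intermediate
20 | (1S,3S,3aR,7R,7aS)-1-[(2S)-2-hydroxyhex-5-en-2-yl]-3-(2-methylprop-2-en-1-yl)-7-(prop-1-en-2-yl)hexahydro-2-benzofuran-4(1H)-one | O=C1[C@@H]2[C@H]([C@@H](CC1)C(C)=C)[C@H](O[C@H]2CC(C)=C)[C@@](C)(O)CCC=C | intermediate
21 | oxonene keto alcohol: cyclohexanone (C11=O, C12 and C13 CH2, C14 isopropenyl) cis-fused at C1–C10 to the C2–O–C9 oxolane, whose C2 and C9 are spanned by C3(OH)(CH3)–C4H2–C5H2–C6H=C7(CH3)–C8H2 (6Z); 1S,2S,3S,9S,10R,14R | O=C1[C@@H]2[C@H]([C@@H](CC1)C(C)=C)[C@@H]3O[C@H]2C/C(C)=C\CC[C@]3(C)O | intermediate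
22 | N,N-dimethylmethyleneiminium iodide | C[N+](C)=C.[I-] | starting material
23 | 21 carrying CH2N(CH3)2 at C12 (C12 configuration not relevant) | O=C1[C@@H]2[C@H]([C@@H](CC1CN(C)C)C(C)=C)[C@@H]3O[C@H]2C/C(C)=C\CC[C@]3(C)O | intermediate
24 | trimethylammonium iodide of 23 | O=C1[C@@H]2[C@H]([C@@H](CC1C[N+](C)(C)C)C(C)=C)[C@@H]3O[C@H]2C/C(C)=C\CC[C@]3(C)O.[I-] | intermediate
25 | 21 carrying an exocyclic methylene (C20) at C12; 1S,2S,3S,9S,10R,14R;6Z | O=C1[C@@H]2[C@H]([C@@H](CC1=C)C(C)=C)[C@@H]3O[C@H]2C/C(C)=C\CC[C@]3(C)O | intermediate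
26 | 21 carrying a β methyl at C12 (12R) | O=C1[C@@H]2[C@H]([C@@H](C[C@H]1C)C(C)=C)[C@@H]3O[C@H]2C/C(C)=C\CC[C@]3(C)O | intermediate
27 | 11β-alcohol of 26; 1S,2S,3S,9S,10S,11R,12R,14R;6Z | O[C@H]1[C@@H]2[C@H]([C@@H](C[C@H]1C)C(C)=C)[C@@H]3O[C@H]2C/C(C)=C\CC[C@]3(C)O | intermediate
28 | acetic anhydride | CC(=O)OC(C)=O | starting material
29 | 11-acetate of 27 | CC(=O)O[C@H]1[C@@H]2[C@H]([C@@H](C[C@H]1C)C(C)=C)[C@@H]3O[C@H]2C/C(C)=C\CC[C@]3(C)O | intermediate
30 | B-alkyl-9-borabicyclo[3.3.1]nonane from 29 (boron on C16, 15S) | CC(=O)O[C@H]1[C@@H]2[C@H]([C@@H](C[C@H]1C)[C@@H](C)CB4C5CCCC4CCC5)[C@@H]3O[C@H]2C/C(C)=C\CC[C@]3(C)O | intermediate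
31 | 29 with C14 bearing (R)-CH(CH3)CH2OH; 1S,2S,3S,9S,10R,11R,12R,14S,15R;6Z | CC(=O)O[C@H]1[C@@H]2[C@H]([C@@H](C[C@H]1C)[C@@H](C)CO)[C@@H]3O[C@H]2C/C(C)=C\CC[C@]3(C)O | intermediate
32 | C16 triflate of 31 | CC(=O)O[C@H]1[C@@H]2[C@H]([C@@H](C[C@H]1C)[C@@H](C)COS(=O)(=O)C(F)(F)F)[C@@H]3O[C@H]2C/C(C)=C\CC[C@]3(C)O | intermediate
33 | 11-acetoxy-4-deoxyasbestinin D; 1S,2S,3S,9S,10R,11R,12R,14S,15R;6Z | CC(=O)O[C@H]1[C@@H]2[C@@H]3[C@@H](C[C@H]1C)[C@@H](C)CO[C@@]1(C)CC/C=C(/C)C[C@@H]2O[C@@H]31 | target

## Step count and risks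
Total steps: 14. Longest linear sequence: 12 (steps 1–4 and 7–14; steps 5 and 6 form the side branch).

**Step 8 (the new cascade).**
- The risks are iodonium chemistry at the other alkenes and a sluggish loss of the secondary iodide.
- The fallback sets out from 17 and comes back at 19, using known reactions only.
- Hydroxyl-directed epoxidation of the allylic alcohol (VO(acac)2, t-BuOOH) gives the epoxy diol F4.
- BF3·OEt2 at −78 °C then triggers the known 2,3-epoxy alcohol semipinacol ring expansion, with C1 shifting anti to the C10–O bond, to give the β-hydroxy ketone F5.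
- The less hindered C9 hydroxyl is mesylated (MsCl, Et3N) to give the mesylate F6.
- The C2 hydroxyl displaces the mesylate with inversion on warming with 2,6-lutidine. The net syn addition of C1 and oxygen across the E alkene is the same as in the cascade and delivers 19, which HF·pyridine converts into 20.

**Step 4 (three-component coupling).**
- The risks are moderate enantioselectivity with an alkenyl Grignard reagent and incomplete anti selectivity against the small Felkin bias of 5.
- The fallback sets out from 6 and 7 and comes back at 9.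
- The magnesium cuprate made from 7 and CuI, with Me3SiCl, gives the racemic silyl enol ether F1.
- MeLi and then Cy2BCl turn it into the dicyclohexylboron enolate F2, whose tight boron chair gives only anti aldols with 5 (H2O2 work-up).
- Because 5 is enantiopure, the two anti adducts are diastereomers. The unwanted diastereomer F3 is removed by chromatography and the other one is 9. This replaces catalyst control by resolution.

**Step 11 (the less stable β methyl at C12).**
- The risk is protonation from the wrong face, or epimerisation before reduction.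
- The fallback sets out from 25 and comes back at 26.
- RhCl(PPh3)3-catalysed 1,4-hydrosilylation with Et3SiH gives the isolable triethylsilyl enol ether F7.
- F7 is protonated under reagent control by a BINOL·SnCl4 Brønsted acid (the antipode matched to α-face delivery) at −78 °C. The resulting 26 is reduced at once with NaBH4 to 27 as in the main route.

## Further compounds
F1 | step 4 | 3-(prop-1-en-2-yl)-1-(trimethylsilyloxy)cyclopent-1-ene (racemic) | C[Si](C)(C)OC1=CC(C(C)=C)CC1
F2 | step 4 | dicyclohexyl[3-(prop-1-en-2-yl)cyclopent-1-en-1-yloxy]borane (racemic) | C1CCCCC1B(OC2=CC(C(C)=C)CC2)C3CCCCC3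
F3 | step 4 | (2S,3S)-2-[(1R,2S)-1-hydroxy-2-methyl-2-(triethylsilyloxy)hex-5-en-1-yl]-3-(prop-1-en-2-yl)cyclopentan-1-one | O=C1CC[C@H](C(C)=C)[C@H]1[C@@H](O)[C@@](C)(O[Si](CC)(CC)CC)CCC=C
F4 | step 8 | (1R,2R,3R)-2-[(1S,2S)-1-hydroxy-2-methyl-2-(triethylsilyloxy)hex-5-en-1-yl]-1-[(2S,3R)-3-(2-methylprop-2-en-1-yl)oxiran-2-yl]-3-(prop-1-en-2-yl)cyclopentan-1-ol | O[C@]1([C@H]2O[C@@H]2CC(C)=C)CC[C@@H](C(C)=C)[C@@H]1[C@H](O)[C@@](C)(O[Si](CC)(CC)CC)CCC=C
F5 | step 8 | ring-expanded β-hydroxy ketone: cyclohexanone bearing at C10 the (9R)-1-hydroxy-3-methylbut-3-enyl group and at C1 the C2 carbinol side chain; 1S,2S,3S,9R,10R,14R | O=C1[C@@H]([C@H](O)CC(C)=C)[C@H]([C@@H](CC1)C(C)=C)[C@H](O)[C@@](C)(O[Si](CC)(CC)CC)CCC=C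
F6 | step 8 | C9 methanesulfonate of F5 | O=C1[C@@H]([C@H](OS(C)(=O)=O)CC(C)=C)[C@H]([C@@H](CC1)C(C)=C)[C@H](O)[C@@](C)(O[Si](CC)(CC)CC)CCC=C
F7 | step 11 | C11 triethylsilyl enol ether (C11=C12, methyl on C12) of 26 | CC[Si](CC)(CC)OC=1[C@@H]2[C@H]([C@@H](CC=1C)C(C)=C)[C@@H]3O[C@H]2C/C(C)=C\CC[C@]3(C)O
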